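**Retrosynthetic overview**
1. Last step: the C15 epoxy triol 26 is joined with two separately made acyl fragments, (Z)-3-methylpent-2-enoyl chloride 31 and (R)-2-methylbutanoic anhydride 33 (C16 together), in a one-pot tin-directed tris-acylation.
2. Ring B (five-membered) is closed late on ring A by a nickel-catalysed reductive alkyne–aldehyde cyclisation between a propynyl arm and an α-silyloxy aldehyde arm held trans-diequatorial; this also sets the E-ethylidene. The oxirane is made afterwards from a tertiary/primary diol.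
3. Ring A functionality: exocyclic methylene by Lombardo methylenation, cis-diol by OsO4 on a Saegusa–Ito enone, propynyl group by conjugate addition anti to C-4.
4. Ring A (six-membered) itself comes from an organocatalytic Michael/aldol annulation that unites two enantiopure fragments of equal size: aldehyde 5 (from 2-methylprop-2-en-1-ol) and vinyl ketone 10 (from (R)-3-hydroxybutyrolactone).
5. Ring order: A (annulation), then B (nickel cyclisation), then the oxirane, then the three esters.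

Convention: hydrindane atoms are numbered C-1 (O-bearing), C-2 (C=O), C-3 (ethylidene), C-3a, C-4 (side chain), C-5, C-6, C-7 (methylidene), C-7a; β is the face of H-3a.
Assumption: the carbinol configuration at C-2 of 21 is irrelevant (it is oxidised in step 17) and is left undefined in its SMILES.

**Route**

Step 1
Reactants: 1 2-methylprop-2-en-1-ol
Product: 2 (S)-(2-methyloxiran-2-yl)methanol
Conditions: Ti(OiPr)4 (5 mol %), L-(+)-diisopropyl tartrate (6 mol %), t-BuOOH, 4 Å molecular sieves, CH2Cl2, −20 °C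
Reagents that add atoms: tert-butyl hydroperoxide, CC(C)(C)OO
Why: Sharpless asymmetric epoxidation of a 2-substituted allylic alcohol, in which the L-(+)-tartrate complex delivers oxygen to the face that gives the (S)-epoxide and so fixes the quaternary carbon that ends as C-2 of the oxirane.

Step 2
Reactants: 2 (S)-(2-methyloxiran-2-yl)methanol
Product: 3 (R)-2-methylpent-4-ene-1,2-diol
Conditions: CH2=CHMgBr (3 equiv), CuI (10 mol %), THF, −30 → 0 °C; then cold 1 M HCl
Reagents that add atoms: vinylmagnesium bromide, C=C[Mg]Br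
Why: copper-catalysed SN2 opening of the epoxide at its CH2 terminus leaves the quaternary carbinol centre untouched (descriptor changes only through priorities).

Step 3
Reactants: 3 (R)-2-methylpent-4-ene-1,2-diol
Product: 4 (R)-2,2,4-trimethyl-4-(prop-2-en-1-yl)-1,3-dioxolane
Conditions: 2,2-dimethoxypropane, PPTS (cat.), CH2Cl2, rt
Reagents that add atoms: 2,2-dimethoxypropane, COC(C)(C)OC
Why: acid-catalysed transketalisation masks the 1,2-diol as an acetonide without touching the stereocentre.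

Step 4
Reactants: 4 (R)-2,2,4-trimethyl-4-(prop-2-en-1-yl)-1,3-dioxolane
Product: 5 2-[(4R)-2,2,4-trimethyl-1,3-dioxolan-4-yl]acetaldehyde
Conditions: O3, CH2Cl2, −78 °C; then PPh3, −78 °C → rt
Reagents that add atoms: ozone, [O-][O+]=O
Why: ozonolysis with reductive work-up cleaves the terminal alkene to the aldehyde, and the quaternary β-centre cannot epimerise.

Step 5
Reactants: 6 (R)-4-hydroxyoxolan-2-one ((R)-3-hydroxy-γ-butyrolactone)
Product: 7 (3R)-3,4-dihydroxy-N-methoxy-N-methylbutanamide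
Conditions: MeNH(OMe)·HCl, AlMe3, CH2Cl2, 0 °C → rt
Reagents that add atoms: N,O-dimethylhydroxylamine hydrochloride, CNOC.Cl
Why: aluminium amide aminolysis of the lactone gives the Weinreb amide and does not involve the carbinol centre (future C-1).

Step 6
Reactants: 7 (3R)-3,4-dihydroxy-N-methoxy-N-methylbutanamide
Product: 8 (3R)-3-hydroxy-N-methoxy-N-methyl-4-(triethylsilyloxy)butanamide
Conditions: Et3SiCl (1.05 equiv), imidazole, CH2Cl2, −30 °C
Reagents that add atoms: chlorotriethylsilane, CC[Si](Cl)(CC)CC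
Why: silylation is selective for the less hindered primary hydroxyl at low temperature.

Step 7
Reactants: 8 (3R)-3-hydroxy-N-methoxy-N-methyl-4-(triethylsilyloxy)butanamide
Product: 9 (3R)-3-(tert-butyldimethylsilyloxy)-N-methoxy-N-methyl-4-(triethylsilyloxy)butanamide
Conditions: t-BuMe2SiOTf, 2,6-lutidine, CH2Cl2, −78 °C
Reagents that add atoms: tert-butyldimethylsilyl trifluoromethanesulfonate, CC(C)(C)[Si](C)(C)OS(=O)(=O)C(F)(F)F
Why: silyl triflate silylation of the remaining secondary hydroxyl gives an orthogonally protected diol (primary Et3Si, secondary t-BuMe2Si).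

Step 8
Reactants: 9 (3R)-3-(tert-butyldimethylsilyloxy)-N-methoxy-N-methyl-4-(triethylsilyloxy)butanamide
Product: 10 (5R)-5-(tert-butyldimethylsilyloxy)-6-(triethylsilyloxy)hex-1-en-3-one
Conditions: CH2=CHMgBr, THF, −20 → 0 °C; inverse quench into cold 1 M HCl
Reagents that add atoms: vinylmagnesium bromide, C=C[Mg]Br
Why: Weinreb ketone synthesis, where the magnesium chelate prevents over-addition and the acidic inverse quench stops the liberated amine adding to the enone.

Step 9
Reactants: 5 2-[(4R)-2,2,4-trimethyl-1,3-dioxolan-4-yl]acetaldehyde; 10 (5R)-5-(tert-butyldimethylsilyloxy)-6-(triethylsilyloxy)hex-1-en-3-one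
Product: 12 (4S)-2-[(1R)-1-(tert-butyldimethylsilyloxy)-2-(triethylsilyloxy)ethyl]-4-[(4R)-2,2,4-trimethyl-1,3-dioxolan-4-yl]cyclohex-2-en-1-one, via keto aldehyde 11 (not isolated)
Conditions: (R)-2-[methoxy(diphenyl)methyl]pyrrolidine (10 mol %), ethyl 3,4-dihydroxybenzoate (20 mol %), neat, 4 °C; then Bn2NH·CF3CO2H (30 mol %), toluene, 50 °C
Reagents that add atoms: none
Why: enamine-catalysed (diarylprolinol ether type) Michael addition, in which the (R)-catalyst shields one face of the E-enamine and gives the 2R aldehyde 11 (future C-4), followed by an ammonium-salt-promoted intramolecular Mannich/aldol condensation that closes ring A.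

Step 10
Reactants: 12 (4S)-2-[(1R)-1-(tert-butyldimethylsilyloxy)-2-(triethylsilyloxy)ethyl]-4-[(4R)-2,2,4-trimethyl-1,3-dioxolan-4-yl]cyclohex-2-en-1-one
Product: 14 (2R,3R,4S)-2-[(1R)-1-(tert-butyldimethylsilyloxy)-2-(triethylsilyloxy)ethyl]-3-(prop-1-yn-1-yl)-4-[(4R)-2,2,4-trimethyl-1,3-dioxolan-4-yl]cyclohexan-1-one, via silyl enol ether 13 (not isolated)
Conditions: MeC≡CZnBr (from MeC≡CMgBr and ZnBr2), Me3SiOTf, THF/Et2O, −40 °C; then 10 % aq. citric acid, THF, 0 °C
Reagents that add atoms: prop-1-ynylzinc bromide, CC#C[Zn]Br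
Why: silyl-triflate-promoted conjugate addition of the zinc acetylide occurs anti to the C-4 substituent, and axial protonation of the enol ether at C-2 (also the thermodynamic outcome) gives the all-equatorial 2,3-trans ketone that defines the trans ring fusion.

Step 11
Reactants: 14 (2R,3R,4S)-2-[(1R)-1-(tert-butyldimethylsilyloxy)-2-(triethylsilyloxy)ethyl]-3-(prop-1-yn-1-yl)-4-[(4R)-2,2,4-trimethyl-1,3-dioxolan-4-yl]cyclohexan-1-one
Product: 16 (4S,5R,6R)-6-[(1R)-1-(tert-butyldimethylsilyloxy)-2-(triethylsilyloxy)ethyl]-5-(prop-1-yn-1-yl)-4-[(4R)-2,2,4-trimethyl-1,3-dioxolan-4-yl]cyclohex-2-en-1-one, via kinetic silyl enol ether 15 (not isolated)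
Conditions: LiN(iPr)2, Me3SiCl, THF, −78 °C; then Pd(OAc)2, MeCN, rt
Reagents that add atoms: none
Why: kinetic deprotonation at the unsubstituted α-CH2 and Saegusa–Ito dehydrogenation place the new enone on the unfunctionalised side without touching a stereocentre.

Step 12
Reactants: 16 (4S,5R,6R)-6-[(1R)-1-(tert-butyldimethylsilyloxy)-2-(triethylsilyloxy)ethyl]-5-(prop-1-yn-1-yl)-4-[(4R)-2,2,4-trimethyl-1,3-dioxolan-4-yl]cyclohex-2-en-1-one
Product: 17 (2S,3S,4R,5R,6R)-6-[(1R)-1-(tert-butyldimethylsilyloxy)-2-(triethylsilyloxy)ethyl]-2,3-dihydroxy-5-(prop-1-yn-1-yl)-4-[(4R)-2,2,4-trimethyl-1,3-dioxolan-4-yl]cyclohexan-1-one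
Conditions: OsO4 (5 mol %), N-methylmorpholine N-oxide, citric acid, acetone/H2O, rt
Reagents that add atoms: N-methylmorpholine N-oxide, C[N+]1([O-])CCOCC1; water, O
Why: Upjohn syn-dihydroxylation of the enone occurs on the face anti to the bulky C-4 substituent, giving the cis-diol trans to the side chain (future C-5 and C-6), while the alkyne is inert.

Step 13
Reactants: 17 (2S,3S,4R,5R,6R)-6-[(1R)-1-(tert-butyldimethylsilyloxy)-2-(triethylsilyloxy)ethyl]-2,3-dihydroxy-5-(prop-1-yn-1-yl)-4-[(4R)-2,2,4-trimethyl-1,3-dioxolan-4-yl]cyclohexan-1-one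
Product: 18 2,3-O-isopropylidene acetal of 17 (all stereocentres as in 17)
Conditions: 2-methoxypropene, PPTS (cat.), CH2Cl2, 0 °C
Reagents that add atoms: 2-methoxypropene, COC(C)=C
Why: acid-catalysed acetonide formation on the cis-1,2-diol protects both hydroxyls for the following steps.

Step 14
Reactants: 18 2,3-O-isopropylidene acetal of 17
Product: 19 methylidene analogue of 18 (ring C=O replaced by C=CH2)
Conditions: Zn, CH2Br2, TiCl4 (preformed Lombardo reagent), THF/CH2Cl2, 0 °C → rt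
Reagents that add atoms: dibromomethane, BrCBr
Why: Lombardo methylenation is non-basic, so the hindered ketone is converted without epimerising the α-centres or eliminating the β-silyloxy group.

Step 15
Reactants: 19 methylidene analogue of 18
Product: 20 (2R)-2-(tert-butyldimethylsilyloxy)-2-(ring)acetaldehyde from 19 (CH2OSiEt3 replaced by CHO)
Conditions: (COCl)2, DMSO, CH2Cl2, −78 → −40 °C; then Et3N, −78 → 0 °C
Reagents that add atoms: none
Why: Swern conditions cleave and oxidise a primary triethylsilyl ether directly to the aldehyde while the secondary tert-butyldimethylsilyl ether survives, and the cold amine quench keeps the α-silyloxy centre intact.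

Step 16
Reactants: 20 (2R)-2-(tert-butyldimethylsilyloxy)-2-(ring)acetaldehyde from 19
Product: 21 (3E)-1β-(tert-butyldimethylsilyloxy)-3-ethylidene-5α,6α-(isopropylidenedioxy)-7-methylidene-4β-[(4R)-2,2,4-trimethyl-1,3-dioxolan-4-yl]-(3aβH,7aαH)-octahydro-1H-inden-2-ol (C-2 epimers)
Conditions: Ni(COD)2 (15 mol %), PBu3 (30 mol %), Et3B, toluene, rt
Reagents that add atoms: none
Why: nickel-catalysed reductive alkyne–aldehyde cyclisation (Montgomery type) proceeds through an oxanickelacycle with syn delivery of hydrogen, which gives the exocyclic E-ethylidene, and the two trans-diequatorial arms can only close to the trans-fused ring B.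

Step 17
Reactants: 21 hydrindan-2-ol (C-2 epimers)
Product: 22 (3E)-1β-(tert-butyldimethylsilyloxy)-3-ethylidene-5α,6α-(isopropylidenedioxy)-7-methylidene-4β-[(4R)-2,2,4-trimethyl-1,3-dioxolan-4-yl]-(3aβH,7aαH)-octahydro-1H-inden-2-one
Conditions: Dess–Martin periodinane, CH2Cl2, 0 °C → rt
Reagents that add atoms: none
Why: Dess–Martin oxidation of the allylic alcohol gives the α-ethylidene ketone and removes the undefined carbinol centre.

Step 18
Reactants: 22 bis-acetonide hydrindan-2-one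
Product: 23 (3E)-1β-(tert-butyldimethylsilyloxy)-4β-[(2R)-1,2-dihydroxypropan-2-yl]-3-ethylidene-5α,6α-dihydroxy-7-methylidene-(3aβH,7aαH)-octahydro-1H-inden-2-one
Conditions: AcOH/H2O/THF (3:1:1), 45 °C
Reagents that add atoms: none
Why: mild acidic hydrolysis removes both acetonides while the secondary tert-butyldimethylsilyl ether and all stereocentres are retained.

Step 19
Reactants: 23 tetraol
Product: 25 (3E)-1β-(tert-butyldimethylsilyloxy)-3-ethylidene-5α,6α-dihydroxy-7-methylidene-4β-[(2R)-2-methyloxiran-2-yl]-(3aβH,7aαH)-octahydro-1H-inden-2-one, via primary tosylate 24 (not isolated)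
Conditions: TsCl (1.1 equiv), Et3N, Me3N·HCl (cat.), CH2Cl2, 0 °C; then K2CO3, MeOH, 0 °C
Reagents that add atoms: none
Why: selective sulfonylation of the only primary hydroxyl and intramolecular Williamson displacement by the tertiary alkoxide form the oxirane without breaking the C–O bond at the quaternary centre, which therefore keeps the configuration set in step 1.

Step 20
Reactants: 25 epoxy diol silyl ether
Product: 26 (3E)-3-ethylidene-1β,5α,6α-trihydroxy-7-methylidene-4β-[(2R)-2-methyloxiran-2-yl]-(3aβH,7aαH)-octahydro-1H-inden-2-one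
Conditions: Bu4NF, AcOH (1:1), THF, 0 °C
Reagents that add atoms: none
Why: buffered fluoride desilylation frees the C-1 hydroxyl without opening the oxirane or isomerising the α-ketol.

Step 21
Reactants: 27 pent-2-ynoic acid
Product: 28 methyl pent-2-ynoate
Conditions: MeOH, H2SO4 (cat.), reflux
Reagents that add atoms: methanol, CO
Why: Fischer esterification provides the ester needed for a clean cuprate addition.

Step 22
Reactants: 28 methyl pent-2-ynoate
Product: 29 methyl (2Z)-3-methylpent-2-enoate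
Conditions: Me2CuLi (from MeLi and CuI), THF, −78 °C; MeOH quench at −78 °C
Reagents that add atoms: lithium dimethylcuprate, [Li+].C[Cu-]C
Why: syn-carbocupration of the ynoate and protonation with retention at low temperature place methyl and hydrogen cis, so the ethyl group is cis to the ester (Z).

Step 23
Reactants: 29 methyl (2Z)-3-methylpent-2-enoate
Product: 30 (2Z)-3-methylpent-2-enoic acid
Conditions: LiOH, THF/H2O, 0 °C → rt; then 1 M HCl
Reagents that add atoms: lithium hydroxide, [Li+].[OH-]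
Why: saponification under mild conditions retains the alkene geometry.

Step 24
Reactants: 30 (2Z)-3-methylpent-2-enoic acid
Product: 31 (2Z)-3-methylpent-2-enoyl chloride
Conditions: 1-chloro-N,N,2-trimethylprop-1-en-1-amine, CH2Cl2, 0 °C → rt
Reagents that add atoms: 1-chloro-N,N,2-trimethylprop-1-en-1-amine, CC(C)=C(Cl)N(C)C
Why: the α-chloroenamine (Ghosez reagent) forms the acid chloride under neutral conditions, which avoids acid- or base-induced Z/E isomerisation and deconjugation.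

Step 25
Reactants: 32 (R)-2-methylbutanoic acid
Product: 33 (R)-2-methylbutanoic anhydride
Conditions: 32 (2 equiv in total), N,N'-dicyclohexylcarbodiimide (1 equiv per 2 equiv of acid), CH2Cl2, 0 °C → rt; filter off the urea
Reagents that add atoms: (R)-2-methylbutanoic acid (the second molecule of 32, which supplies the second acyl group), CC[C@@H](C)C(=O)O
Why: carbodiimide-mediated dehydrative coupling, in which one acid molecule is activated as its O-acylisourea and acylates a second acid molecule to give the symmetric anhydride without touching the α-stereocentres.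

Step 26
Reactants: 26 epoxy triol; 31 (2Z)-3-methylpent-2-enoyl chloride; 33 (R)-2-methylbutanoic anhydride
Product: 36 (1R,3E,3aS,4R,5S,6R,7aS)-3-ethylidene-7-methylidene-4-[(2R)-2-methyloxiran-2-yl]-2-oxooctahydro-1H-indene-1,5,6-triyl 1,6-bis[(2R)-2-methylbutanoate] 5-[(2Z)-3-methylpent-2-enoate], via stannylene acetal 34 (not isolated), via tin ether 35 (not isolated)
Conditions: Bu2Sn(OMe)2 (1.05 equiv), toluene, rt, then evaporation; 31 (1.05 equiv), CH2Cl2, −20 → 0 °C; then 33 (4 equiv), DMAP, pyridine, CH2Cl2, 0 °C → rt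
Reagents that add atoms: none
Why: stannylene-acetal-directed acylation of the cis-diol takes place at the equatorial 5-oxygen, and DMAP-catalysed acylation (one acyl group from each of two anhydride molecules) then esterifies the axial allylic 6-oxygen and the C-1 ketol hydroxyl with retention at every carbinol centre.

**Compound list**
1 | 2-methylprop-2-en-1-ol | C=C(C)CO | starting material
2 | (S)-(2-methyloxiran-2-yl)methanol | OC[C@@]1(C)CO1 | intermediate
3 | (R)-2-methylpent-4-ene-1,2-diol | C=CC[C@@](C)(O)CO | intermediate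
4 | (R)-2,2,4-trimethyl-4-(prop-2-en-1-yl)-1,3-dioxolane | C=CC[C@]1(C)COC(C)(C)O1 | intermediate
5 | 2-[(4R)-2,2,4-trimethyl-1,3-dioxolan-4-yl]acetaldehyde | O=CC[C@]1(C)COC(C)(C)O1 | intermediate
6 | (R)-4-hydroxyoxolan-2-one | O=C1C[C@@H](O)CO1 | starting material
7 | (3R)-3,4-dihydroxy-N-methoxy-N-methylbutanamide | CON(C)C(=O)C[C@@H](O)CO | intermediate
8 | (3R)-3-hydroxy-N-methoxy-N-methyl-4-(triethylsilyloxy)butanamide | CON(C)C(=O)C[C@@H](O)CO[Si](CC)(CC)CC | intermediate
9 | (3R)-3-(tert-butyldimethylsilyloxy)-N-methoxy-N-methyl-4-(triethylsilyloxy)butanamide | CON(C)C(=O)C[C@@H](O[Si](C)(C)C(C)(C)C)CO[Si](CC)(CC)CC | intermediate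
10 | (5R)-5-(tert-butyldimethylsilyloxy)-6-(triethylsilyloxy)hex-1-en-3-one | C=CC(=O)C[C@@H](O[Si](C)(C)C(C)(C)C)CO[Si](CC)(CC)CC | intermediate
11 | (2R,7R)-7-(tert-butyldimethylsilyloxy)-5-oxo-8-(triethylsilyloxy)-2-[(4R)-2,2,4-trimethyl-1,3-dioxolan-4-yl]octanal | O=C[C@@H]([C@]1(C)COC(C)(C)O1)CCC(=O)C[C@@H](O[Si](C)(C)C(C)(C)C)CO[Si](CC)(CC)CC | intermediate
12 | (4S)-2-[(1R)-1-(tert-butyldimethylsilyloxy)-2-(triethylsilyloxy)ethyl]-4-[(4R)-2,2,4-trimethyl-1,3-dioxolan-4-yl]cyclohex-2-en-1-one | O=C1CC[C@H]([C@]2(C)COC(C)(C)O2)C=C1[C@@H](O[Si](C)(C)C(C)(C)C)CO[Si](CC)(CC)CC | intermediate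
13 | C1–C2 trimethylsilyl enol ether of ketone 14 (C-3, C-4 and side chains as in 14) | C[Si](C)(C)OC1=C([C@@H](O[Si](C)(C)C(C)(C)C)CO[Si](CC)(CC)CC)[C@H](C#CC)[C@@H]([C@]2(C)COC(C)(C)O2)CC1 | intermediate
14 | (2R,3R,4S)-2-[(1R)-1-(tert-butyldimethylsilyloxy)-2-(triethylsilyloxy)ethyl]-3-(prop-1-yn-1-yl)-4-[(4R)-2,2,4-trimethyl-1,3-dioxolan-4-yl]cyclohexan-1-one | O=C1CC[C@H]([C@]2(C)COC(C)(C)O2)[C@@H](C#CC)[C@@H]1[C@@H](O[Si](C)(C)C(C)(C)C)CO[Si](CC)(CC)CC | intermediate
15 | C1–C6 trimethylsilyl enol ether of ketone 14 (C-2, C-3, C-4 as in 14) | C[Si](C)(C)OC1=CC[C@H]([C@]2(C)COC(C)(C)O2)[C@@H](C#CC)[C@@H]1[C@@H](O[Si](C)(C)C(C)(C)C)CO[Si](CC)(CC)CC | intermediate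
16 | (4S,5R,6R)-6-[(1R)-1-(tert-butyldimethylsilyloxy)-2-(triethylsilyloxy)ethyl]-5-(prop-1-yn-1-yl)-4-[(4R)-2,2,4-trimethyl-1,3-dioxolan-4-yl]cyclohex-2-en-1-one | O=C1C=C[C@H]([C@]2(C)COC(C)(C)O2)[C@@H](C#CC)[C@@H]1[C@@H](O[Si](C)(C)C(C)(C)C)CO[Si](CC)(CC)CC | intermediate
17 | (2S,3S,4R,5R,6R)-6-[(1R)-1-(tert-butyldimethylsilyloxy)-2-(triethylsilyloxy)ethyl]-2,3-dihydroxy-5-(prop-1-yn-1-yl)-4-[(4R)-2,2,4-trimethyl-1,3-dioxolan-4-yl]cyclohexan-1-one | O=C1[C@@H](O)[C@@H](O)[C@H]([C@]2(C)COC(C)(C)O2)[C@@H](C#CC)[C@@H]1[C@@H](O[Si](C)(C)C(C)(C)C)CO[Si](CC)(CC)CC | intermediate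
18 | 2,3-O-isopropylidene acetal of 17 (cis-fused acetonide; other centres as in 17) | O=C1[C@H]2OC(C)(C)O[C@H]2[C@H]([C@]3(C)COC(C)(C)O3)[C@@H](C#CC)[C@@H]1[C@@H](O[Si](C)(C)C(C)(C)C)CO[Si](CC)(CC)CC | intermediate
19 | methylidene analogue of 18 (ring C=O replaced by C=CH2) | C=C1[C@H]2OC(C)(C)O[C@H]2[C@H]([C@]3(C)COC(C)(C)O3)[C@@H](C#CC)[C@@H]1[C@@H](O[Si](C)(C)C(C)(C)C)CO[Si](CC)(CC)CC | intermediate
20 | (2R)-2-(tert-butyldimethylsilyloxy)acetaldehyde carrying the ring of 19 at C-2 (CH2OSiEt3 of 19 replaced by CHO) | C=C1[C@H]2OC(C)(C)O[C@H]2[C@H]([C@]3(C)COC(C)(C)O3)[C@@H](C#CC)[C@@H]1[C@@H](O[Si](C)(C)C(C)(C)C)C=O | intermediate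
21 | (3E)-1β-(tert-butyldimethylsilyloxy)-3-ethylidene-5α,6α-(isopropylidenedioxy)-7-methylidene-4β-[(4R)-2,2,4-trimethyl-1,3-dioxolan-4-yl]-(3aβH,7aαH)-octahydro-1H-inden-2-ol, C-2 epimers | C=C1[C@@H]2[C@H](/C(=C\C)C(O)[C@@H]2O[Si](C)(C)C(C)(C)C)[C@@H]([C@]3(C)COC(C)(C)O3)[C@@H]4OC(C)(C)O[C@H]14 | intermediate
22 | (3E)-1β-(tert-butyldimethylsilyloxy)-3-ethylidene-5α,6α-(isopropylidenedioxy)-7-methylidene-4β-[(4R)-2,2,4-trimethyl-1,3-dioxolan-4-yl]-(3aβH,7aαH)-octahydro-1H-inden-2-one | C=C1[C@@H]2[C@H](/C(=C\C)C(=O)[C@@H]2O[Si](C)(C)C(C)(C)C)[C@@H]([C@]3(C)COC(C)(C)O3)[C@@H]4OC(C)(C)O[C@H]14 | intermediate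
23 | (3E)-1β-(tert-butyldimethylsilyloxy)-4β-[(2R)-1,2-dihydroxypropan-2-yl]-3-ethylidene-5α,6α-dihydroxy-7-methylidene-(3aβH,7aαH)-octahydro-1H-inden-2-one | C=C1[C@@H]2[C@H](/C(=C\C)C(=O)[C@@H]2O[Si](C)(C)C(C)(C)C)[C@@H]([C@@](C)(O)CO)[C@H](O)[C@@H]1O | intermediate
24 | primary 4-methylbenzenesulfonate of 23 (at the side-chain CH2OH) | C=C1[C@@H]2[C@H](/C(=C\C)C(=O)[C@@H]2O[Si](C)(C)C(C)(C)C)[C@@H]([C@@](C)(O)COS(=O)(=O)c3ccc(C)cc3)[C@H](O)[C@@H]1O | intermediate
25 | (3E)-1β-(tert-butyldimethylsilyloxy)-3-ethylidene-5α,6α-dihydroxy-7-methylidene-4β-[(2R)-2-methyloxiran-2-yl]-(3aβH,7aαH)-octahydro-1H-inden-2-one | C=C1[C@@H]2[C@H](/C(=C\C)C(=O)[C@@H]2O[Si](C)(C)C(C)(C)C)[C@@H]([C@]3(C)CO3)[C@H](O)[C@@H]1O | intermediate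
26 | (3E)-3-ethylidene-1β,5α,6α-trihydroxy-7-methylidene-4β-[(2R)-2-methyloxiran-2-yl]-(3aβH,7aαH)-octahydro-1H-inden-2-one | C=C1[C@@H]2[C@H](/C(=C\C)C(=O)[C@@H]2O)[C@@H]([C@]3(C)CO3)[C@H](O)[C@@H]1O | intermediate
27 | pent-2-ynoic acid | CCC#CC(=O)O | starting material
28 | methyl pent-2-ynoate | CCC#CC(=O)OC | intermediate
29 | methyl (2Z)-3-methylpent-2-enoate | COC(=O)/C=C(/C)CC | intermediate
30 | (2Z)-3-methylpent-2-enoic acid | OC(=O)/C=C(/C)CC | intermediate
31 | (2Z)-3-methylpent-2-enoyl chloride | ClC(=O)/C=C(/C)CC | intermediate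
32 | (R)-2-methylbutanoic acid | CC[C@@H](C)C(=O)O | starting material
33 | (R)-2-methylbutanoic anhydride | CC[C@@H](C)C(=O)OC(=O)[C@H](C)CC | intermediate
34 | 5α,6α-O-dibutylstannylene acetal of 26 | C=C1[C@@H]2[C@H](/C(=C\C)C(=O)[C@@H]2O)[C@@H]([C@]3(C)CO3)[C@@H]4O[Sn](CCCC)(CCCC)O[C@H]14 | intermediate
35 | 5α-O-[(2Z)-3-methylpent-2-enoyl] 6α-O-(chlorodibutylstannyl) derivative of 26 | C=C1[C@@H]2[C@H](/C(=C\C)C(=O)[C@@H]2O)[C@@H]([C@]3(C)CO3)[C@H](OC(=O)/C=C(/C)CC)[C@@H]1O[Sn](Cl)(CCCC)CCCC | intermediate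
36 | (1R,3E,3aS,4R,5S,6R,7aS)-3-ethylidene-7-methylidene-4-[(2R)-2-methyloxiran-2-yl]-2-oxooctahydro-1H-indene-1,5,6-triyl 1,6-bis[(2R)-2-methylbutanoate] 5-[(2Z)-3-methylpent-2-enoate] | C=C1[C@@H]2[C@H](/C(=C\C)C(=O)[C@@H]2OC(=O)[C@H](C)CC)[C@@H]([C@]2(C)CO2)[C@H](OC(=O)/C=C(/C)CC)[C@@H]1OC(=O)[C@H](C)CC | target

**Step count**
Total step count: 26. Longest linear sequence: 17 steps (steps 1–4 or 5–8, then 9–20, then 26); the two branches to 31 and 33 (steps 21–25) run in parallel.

**Steps most likely to fail, with fallbacks**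

Step 9 (annulation). Aldehyde 5 carries a β-oxygen, so its enamine may eliminate before it adds to 10, and 10 is itself base-sensitive. The fallback sets out from 5 and returns at 11, which is cyclised to 12 as in step 9. It replaces enamine catalysis by an auxiliary-controlled Michael addition. Pinnick oxidation (NaClO2, NaH2PO4, 2-methylbut-2-ene) gives 2-[(4R)-2,2,4-trimethyl-1,3-dioxolan-4-yl]acetic acid F1. Mixed-anhydride coupling (t-BuCOCl, Et3N, then lithiated (R)-4-benzyl-1,3-oxazolidin-2-one) gives the N-acyl oxazolidinone F2. Its chlorotitanium enolate (TiCl3(OiPr), iPr2NEt, CH2Cl2, −78 °C) adds to 10 on the face opposite the benzyl group to give the Michael adduct imide F3. EtSLi then cleaves the auxiliary to the S-ethyl thioester F4, and Fukuyama reduction (Et3SiH, Pd/C) delivers 11.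

Step 10 (conjugate propynylation). The enone is α-substituted and carries acid-sensitive groups that may not tolerate the silyl triflate. The fallback sets out from 12 and returns at 14. It uses a nickel-catalysed conjugate addition of dimethyl(prop-1-ynyl)aluminium (Me2AlC≡CMe, Ni(acac)2 and i-Bu2AlH as catalyst precursors, Et2O, −5 °C), followed by cold aqueous NH4Cl. The aluminium enolate is protonated directly, so no silyl triflate and no enol ether is involved, and no compound outside the list is formed (F0).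

Step 26 (one-pot tris-acylation). The regioselectivity on the free triol or acyl migration may fail. The fallback sets out from 25, with C-1 still silylated, and returns at 36. It builds the esters one at a time under catalyst control. Borinic-acid-catalysed acylation of the cis-diol at the equatorial oxygen (Ph2BOCH2CH2NH2 10 mol %, 31, iPr2NEt, MeCN, 0 °C) gives the 5-enoate 6-alcohol F5. Treatment with 33 and DMAP gives the 5,6-diester silyl ether F6. Bu4NF/AcOH gives the C-1 ketol diester F7, and Steglich esterification with 32 (N,N'-dicyclohexylcarbodiimide, DMAP) gives 36.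

**Further compounds**
F1 | step 9 | 2-[(4R)-2,2,4-trimethyl-1,3-dioxolan-4-yl]acetic acid | OC(=O)C[C@]1(C)COC(C)(C)O1
F2 | step 9 | (4R)-4-benzyl-3-{2-[(4R)-2,2,4-trimethyl-1,3-dioxolan-4-yl]acetyl}-1,3-oxazolidin-2-one | O=C(C[C@]1(C)COC(C)(C)O1)N1[C@H](Cc2ccccc2)COC1=O
F3 | step 9 | (4R)-4-benzyl-3-{(2R,7R)-7-(tert-butyldimethylsilyloxy)-5-oxo-8-(triethylsilyloxy)-2-[(4R)-2,2,4-trimethyl-1,3-dioxolan-4-yl]octanoyl}-1,3-oxazolidin-2-one | O=C([C@@H]([C@]1(C)COC(C)(C)O1)CCC(=O)C[C@@H](O[Si](C)(C)C(C)(C)C)CO[Si](CC)(CC)CC)N1[C@H](Cc2ccccc2)COC1=O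
F4 | step 9 | S-ethyl (2R,7R)-7-(tert-butyldimethylsilyloxy)-5-oxo-8-(triethylsilyloxy)-2-[(4R)-2,2,4-trimethyl-1,3-dioxolan-4-yl]octanethioate | CCSC(=O)[C@@H]([C@]1(C)COC(C)(C)O1)CCC(=O)C[C@@H](O[Si](C)(C)C(C)(C)C)CO[Si](CC)(CC)CC
F0 | step 10 | none | none
F5 | step 26 | 5α-O-[(2Z)-3-methylpent-2-enoyl] derivative of 25 (6α-OH free, 1β-silyl ether) | C=C1[C@@H]2[C@H](/C(=C\C)C(=O)[C@@H]2O[Si](C)(C)C(C)(C)C)[C@@H]([C@]3(C)CO3)[C@H](OC(=O)/C=C(/C)CC)[C@@H]1O
F6 | step 26 | 5α-O-[(2Z)-3-methylpent-2-enoyl] 6α-O-[(2R)-2-methylbutanoyl] derivative of 25 (1β-silyl ether) | C=C1[C@@H]2[C@H](/C(=C\C)C(=O)[C@@H]2O[Si](C)(C)C(C)(C)C)[C@@H]([C@]3(C)CO3)[C@H](OC(=O)/C=C(/C)CC)[C@@H]1OC(=O)[C@H](C)CC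
F7 | step 26 | 5α-O-[(2Z)-3-methylpent-2-enoyl] 6α-O-[(2R)-2-methylbutanoyl] derivative of 26 (1β-OH free) | C=C1[C@@H]2[C@H](/C(=C\C)C(=O)[C@@H]2O)[C@@H]([C@]3(C)CO3)[C@H](OC(=O)/C=C(/C)CC)[C@@H]1OC(=O)[C@H](C)CC
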